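## Retrosynthetic overview
1. The formyl group goes in last, from an aryl iodide. Until then the iodine blocks the phenol's ortho position next to the side chain.
2. The indane comes from a 3‑(1‑aryl‑2,2‑dimethylbut‑3‑enyl)phenol. Oxidative para C–C closure gives a 2,2‑dimethyltetralin‑type cation. This contracts 6→5 by a 1,2‑shift of the diarylmethine carbon and loses H⁺ to give the isopropylidene group.
3. That phenol comes from a diaryl carbinol and a prenylsilane. γ‑Attack makes the C–CMe2 bond and sets the methine centre.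
4. The carbinol comes from 3‑bromophenol MOM ether and a benzodioxane aldehyde. The aldehyde comes from p‑cresol (double formylation, then aryl C→O shift) and an epoxy nosylate made from prenol, which sets the dioxane centre.
5. Ring order: the 1,4‑dioxane first, then a transient six‑membered carbocycle, then the five‑membered ring in the same operation.

Assumption: the MOM ether of 3‑bromophenol is bought as such, and the catalyst enantiomer for the allylation step has to be fixed by a first screen.

## Route

Step 1
Reactants: 1 p‑cresol (4‑methylphenol)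
Product: 2 2‑hydroxy‑5‑methylbenzene‑1,3‑dicarbaldehyde
Conditions: hexamethylenetetramine (4 equiv), CF3CO2H, reflux; then 4 M HCl, rt
Reagents that add atoms: hexamethylenetetramine C1N2CN3CN1CN(C2)C3; water O
Why: Double Duff formylation takes both free ortho positions because the para position carries the methyl group, and no stereocentre is involved.

Step 2
Reactants: 2 2‑hydroxy‑5‑methylbenzene‑1,3‑dicarbaldehyde
Product: 4 2,3‑dihydroxy‑5‑methylbenzaldehyde, via aryl formate 3 (not isolated)
Conditions: H2O2 (1.05 equiv), aq NaOH, 0 °C to rt; then HCl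
Reagents that add atoms: hydrogen peroxide OO
Why: In this Dakin oxidation hydroperoxide adds to one formyl group, the aryl group shifts from C to O and the formate is hydrolysed, and the catecholate formed is far less electrophilic, so the second formyl group survives.

Step 3
Reactants: 5 prenol (3‑methylbut‑2‑en‑1‑ol)
Product: 7 [(2R)‑3,3‑dimethyloxiran‑2‑yl]methyl 4‑nitrobenzenesulfonate, via epoxy alcohol 6 (not isolated)
Conditions: Ti(Oi‑Pr)4 (5 mol%), D‑(−)‑DIPT (6 mol%), t‑BuOOH, 4 Å MS, CH2Cl2, −20 °C; then Et3N, DMAP (cat.), 4‑NsCl, −10 °C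
Reagents that add atoms: tert‑butyl hydroperoxide CC(C)(C)OO; 4‑nitrobenzenesulfonyl chloride O=S(=O)(Cl)c1ccc(cc1)[N+](=O)[O-]
Why: Sharpless asymmetric epoxidation with the D‑tartrate gives the (R)‑oxirane carbon (ee raised by crystallising 7), and sulfonylation in the same flask avoids isolating the water‑soluble epoxy alcohol.

Step 4
Reactants: 4 2,3‑dihydroxy‑5‑methylbenzaldehyde; 7 [(2R)‑3,3‑dimethyloxiran‑2‑yl]methyl 4‑nitrobenzenesulfonate
Product: 9 (3S)‑3‑(2‑hydroxypropan‑2‑yl)‑7‑methyl‑2,3‑dihydro‑1,4‑benzodioxine‑5‑carbaldehyde, via epoxide ether 8 (not isolated)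
Conditions: NaH (2.1 equiv), DMSO–THF, 0 °C; 7, rt to 60 °C
Reagents that add atoms: none
Why: In this Williamson‑type annulation the non‑chelated 3‑phenoxide of the dianion displaces the nosylate first, then the 2‑phenoxide opens the oxirane 6‑exo at the secondary carbon by SN2 with inversion, so (R)‑7 gives the (S)‑dioxane centre.

Step 5
Reactants: 10 1‑bromo‑3‑(methoxymethoxy)benzene; 9 (3S)‑3‑(2‑hydroxypropan‑2‑yl)‑7‑methyl‑2,3‑dihydro‑1,4‑benzodioxine‑5‑carbaldehyde
Product: 13 [2‑iodo‑3‑(methoxymethoxy)phenyl][(3S)‑3‑(2‑hydroxypropan‑2‑yl)‑7‑methyl‑2,3‑dihydro‑1,4‑benzodioxin‑5‑yl]methanol (both carbinol epimers), via aryllithium 11 (not isolated), via carbinol 12 (not isolated)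
Conditions: 10, n‑BuLi, THF, −78 °C; 9 pre‑treated with NaH (1.05 equiv); then n‑BuLi (1.3 equiv), TMEDA, 0 °C; I2, −78 °C
Reagents that add atoms: iodine II
Why: Br–Li exchange and 1,2‑addition are followed by directed ortho‑metalation at the position between OMOM and the benzylic alkoxide (two cooperating directing groups) and iodination, and the carbinol configuration does not matter because it is erased in step 7.

Step 6
Reactants: 14 prenyl chloride (1‑chloro‑3‑methylbut‑2‑ene)
Product: 16 trimethyl(3‑methylbut‑2‑en‑1‑yl)silane, via prenylmagnesium chloride 15 (not isolated)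
Conditions: Mg, Me3SiCl, THF, 0 °C to rt
Reagents that add atoms: chlorotrimethylsilane C[Si](C)(C)Cl
Why: In this Barbier‑type silylation the allylic Grignard reagent is trapped by the silyl chloride at its unhindered primary terminus.

Step 7
Reactants: 13 the iodo carbinol from step 5; 16 trimethyl(3‑methylbut‑2‑en‑1‑yl)silane
Product: 18 3‑{(1R)‑1‑[(3S)‑3‑(2‑hydroxypropan‑2‑yl)‑7‑methyl‑2,3‑dihydro‑1,4‑benzodioxin‑5‑yl]‑2,2‑dimethylbut‑3‑en‑1‑yl}‑2‑iodophenol, via MOM ether 17 (not isolated)
Conditions: chiral confined imidodiphosphorimidate Brønsted acid (3 mol%), 16 (3 equiv), toluene, −60 °C; then 1.25 M HCl in MeOH, 40 °C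
Reagents that add atoms: none
Why: Proposed new method: the strong confined chiral acid (silylated in situ by 16) ionises the doubly benzylic carbinol to a diarylmethyl cation held as a contact ion pair in the chiral anion pocket, the prenylsilane attacks one face through its γ‑carbon (SE2′, β‑silyl stabilisation) so that the C–CMe2 bond and the (R)‑methine centre are set under catalyst control from either carbinol epimer, and methanolic HCl then removes the MOM group and any O‑silyl group; the closest known reactions are the Hosomi–Sakurai allylation of benzhydrols and catalytic enantioconvergent SN1 allylations of carbocations paired with chiral anions.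

Step 8
Reactants: 18 the phenol from step 7
Product: 19 (3R)‑4‑iodo‑3‑[(3S)‑3‑(2‑hydroxypropan‑2‑yl)‑7‑methyl‑2,3‑dihydro‑1,4‑benzodioxin‑5‑yl]‑2‑(propan‑2‑ylidene)‑2,3‑dihydro‑1H‑inden‑5‑ol
Conditions: PhI(OAc)2 (1.0 equiv, slow addition), (CF3)2CHOH–CH2Cl2, −20 °C
Reagents that add atoms: none
Why: Proposed new method: ligand exchange of the phenol at iodine(III) makes its free para carbon electrophilic (the ortho site next to the side chain is blocked by iodine and the fully etherified arene is not activated), the terminal CH2 of the vinyl group closes a six‑membered ring, the charge building up at the neopentyl‑type CH is relieved by an antiperiplanar 1,2‑shift of the diarylmethine carbon from CMe2 to that CH with retention (6→5 ring contraction, helped by release of strain in the crowded C–CMe2 bond), the tertiary cation loses the ring proton to give the isopropylidene group and the dienone tautomerises to the phenol; the closest known reactions are iodine(III)‑mediated phenol dearomatisations that end in Wagner–Meerwein or pinacol shifts and the retropinacol contraction of 2,2‑dimethylcyclohexyl cations to isopropylidenecyclopentanes.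

Step 9
Reactants: 19 the iodo indanol from step 8
Product: 21 diaporindene H, (3S)‑5‑hydroxy‑3‑[(3S)‑3‑(2‑hydroxypropan‑2‑yl)‑7‑methyl‑2,3‑dihydro‑1,4‑benzodioxin‑5‑yl]‑2‑(propan‑2‑ylidene)‑2,3‑dihydro‑1H‑indene‑4‑carbaldehyde, via arylmagnesium species 20 (not isolated)
Conditions: i‑PrMgCl·LiCl (3.5 equiv), THF, −20 to 0 °C; DMF; 1 M HCl, 0 °C
Reagents that add atoms: N,N‑dimethylformamide CN(C)C=O
Why: After both OH groups are deprotonated, iodine–magnesium exchange and Bouveault‑type formylation place CHO exactly where the iodine stood, the Grignard reagent is too weak a base to remove the doubly benzylic proton, and the geometry at the methine carbon is unchanged (the descriptor changes from R to S only because I is replaced by CHO).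

## Compound list
1 | p‑cresol | Cc1ccc(O)cc1 | starting material
2 | 2‑hydroxy‑5‑methylbenzene‑1,3‑dicarbaldehyde | Cc1cc(C=O)c(O)c(C=O)c1 | intermediate
3 | 3‑formyl‑2‑hydroxy‑5‑methylphenyl formate | Cc1cc(C=O)c(O)c(OC=O)c1 | intermediate (not isolated)
4 | 2,3‑dihydroxy‑5‑methylbenzaldehyde | Cc1cc(O)c(O)c(C=O)c1 | intermediate
5 | prenol | CC(C)=CCO | starting material
6 | [(2R)‑3,3‑dimethyloxiran‑2‑yl]methanol | CC1(C)O[C@@H]1CO | intermediate (not isolated)
7 | [(2R)‑3,3‑dimethyloxiran‑2‑yl]methyl 4‑nitrobenzenesulfonate | CC1(C)O[C@@H]1COS(=O)(=O)c1ccc(cc1)[N+](=O)[O-] | intermediate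
8 | 3‑{[(2R)‑3,3‑dimethyloxiran‑2‑yl]methoxy}‑2‑hydroxy‑5‑methylbenzaldehyde | CC1(C)O[C@@H]1COc1cc(C)cc(C=O)c1O | intermediate (not isolated)
9 | (3S)‑3‑(2‑hydroxypropan‑2‑yl)‑7‑methyl‑2,3‑dihydro‑1,4‑benzodioxine‑5‑carbaldehyde | O=Cc1cc(C)cc2c1O[C@H](C(C)(C)O)CO2 | intermediate
10 | 1‑bromo‑3‑(methoxymethoxy)benzene | COCOc1cccc(Br)c1 | starting material
11 | 3‑(methoxymethoxy)phenyllithium | [Li]c1cccc(OCOC)c1 | intermediate (not isolated)
12 | diaryl carbinol without iodine (formed as its dialkoxide) | OC(c1cccc(OCOC)c1)c1cc(C)cc2c1O[C@H](C(C)(C)O)CO2 | intermediate (not isolated)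
13 | iodo diaryl carbinol, both carbinol epimers | OC(c1cccc(OCOC)c1I)c1cc(C)cc2c1O[C@H](C(C)(C)O)CO2 | intermediate
14 | prenyl chloride | CC(C)=CCCl | starting material
15 | prenylmagnesium chloride | CC(C)=CC[Mg]Cl | intermediate (not isolated)
16 | trimethyl(3‑methylbut‑2‑en‑1‑yl)silane | CC(C)=CC[Si](C)(C)C | intermediate
17 | (1R)‑reverse‑prenylated diarylmethane, MOM ether | C=CC(C)(C)[C@@H](c1cccc(OCOC)c1I)c1cc(C)cc2c1O[C@H](C(C)(C)O)CO2 | intermediate (not isolated)
18 | (1R)‑reverse‑prenylated diarylmethane, free phenol | C=CC(C)(C)[C@@H](c1cccc(O)c1I)c1cc(C)cc2c1O[C@H](C(C)(C)O)CO2 | intermediate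
19 | (3R)‑4‑iodo‑3‑aryl‑2‑(propan‑2‑ylidene)indan‑5‑ol | CC(C)=C1Cc2ccc(O)c(I)c2[C@H]1c1cc(C)cc2c1O[C@H](C(C)(C)O)CO2 | intermediate
20 | arylmagnesium bis(magnesium alkoxide) | CC(C)=C1Cc2ccc(O[Mg]Cl)c([Mg]Cl)c2[C@H]1c1cc(C)cc2c1O[C@H](C(C)(C)O[Mg]Cl)CO2 | intermediate (not isolated)
21 | diaporindene H | CC(C)=C1Cc2ccc(O)c(C=O)c2[C@H]1c1cc(C)cc2c1O[C@H](C(C)(C)O)CO2 | target

## Step count and risks
Total: 9 steps. Longest linear sequence: 7 steps (1, 2, 4, 5, 7, 8, 9).

**Most likely to fail: step 8 (new).**
- The monosubstituted alkene is a weak π‑nucleophile.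
- Product 19 is a 4‑alkylphenol and can be over‑oxidised.
- The shift could pass through a free diarylmethyl cation and erode the methine centre.

The fallback uses known reactions, sets out from 18 and comes back at 19. mCPBA turns the vinyl group into the terminal epoxide F1. KOt‑Bu in t‑BuOH lets the phenoxide attack the oxirane CH2 through its para carbon; only the phenol ring is nucleophilic under base. This gives, after removal of the cis epimer, the trans‑tetralol F2. MsCl/Et3N gives the bis‑mesylate F3. Heating in 2,4,6‑collidine ionises the equatorial neopentyl‑type mesylate with the same 1,2‑shift (the classical retropinacol contraction of a 2,2‑dimethylcyclohexyl sulfonate) to give the aryl mesylate F4. KOH/MeOH then frees 19.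

**Second: step 7 (new).** Facial control over a hindered, di‑ortho‑substituted diarylmethyl cation is untested. The fallback uses known chemistry, sets out from 13 and 16 and comes back at 18. An FeCl3‑catalysed Hosomi–Sakurai reaction without stereocontrol gives 17 together with the epimeric MOM ether F5. HCl/MeOH gives 18 and the epimeric phenol F6. These are diastereomers because the dioxane centre is fixed, and they are separated by chromatography.

**Third: step 9.** The iodine–magnesium exchange is slow on a hindered, electron‑rich iodophenoxide. The fallback sets out from 19 and comes back at 21. It is a palladium‑catalysed reductive carbonylation (Pd(OAc)2, di(1‑adamantyl)‑n‑butylphosphine, CO/H2, TMEDA, toluene, 100 °C). This replaces the organometallic route and makes no new compound.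

Further compounds
F1 | step 8 | 3‑{(1R)‑1‑aryl‑2‑methyl‑2‑(oxiran‑2‑yl)propyl}‑2‑iodophenol (both oxirane epimers) | CC(C)(C1CO1)[C@@H](c1cccc(O)c1I)c1cc(C)cc2c1O[C@H](C(C)(C)O)CO2
F2 | step 8 | 2,4‑trans‑4‑aryl‑5‑iodo‑3,3‑dimethyl‑1,2,3,4‑tetrahydronaphthalene‑2,6‑diol | CC1(C)[C@H](O)Cc2ccc(O)c(I)c2[C@H]1c1cc(C)cc2c1O[C@H](C(C)(C)O)CO2
F3 | step 8 | 2,6‑bis(methanesulfonate) of F2 | CC1(C)[C@H](OS(C)(=O)=O)Cc2ccc(OS(C)(=O)=O)c(I)c2[C@H]1c1cc(C)cc2c1O[C@H](C(C)(C)O)CO2
F4 | step 8 | aryl methanesulfonate of 19 | CC(C)=C1Cc2ccc(OS(C)(=O)=O)c(I)c2[C@H]1c1cc(C)cc2c1O[C@H](C(C)(C)O)CO2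
F5 | step 7 | (1S)‑epimer of 17 | C=CC(C)(C)[C@H](c1cccc(OCOC)c1I)c1cc(C)cc2c1O[C@H](C(C)(C)O)CO2
F6 | step 7 | (1S)‑epimer of 18 | C=CC(C)(C)[C@H](c1cccc(O)c1I)c1cc(C)cc2c1O[C@H](C(C)(C)O)CO2
F0 | step 9 | none | none
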